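**Retrosynthetic overview** (terpenoid numbering: ring A = C1–C5 and C10, ring B = C5–C10, C11 = benzylic CH2; systematic names use naphthalene locants)

- End game: the aminoquinone comes from a 2-hydroxy-5-methoxyquinone by OMe/NHR exchange with (S)-2-methylbutylamine; the quinone comes from a 2,3,5,6-tetramethoxybenzyl group by oxidative demethylation and selective hydrolysis.
- C8–CH3 comes from a C8 ketone (methylenation, face-selective hydrogenation); C5=C6 from reductive expulsion of a C5 methoxy group γ to the C8 enone with α-protonation; quaternary C9 from two enolate alkylations (CH3, then ArCH2 anti to ring A).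
- Key disconnection C1–C10: ring A is closed onto a dearomatised ring B in a one-pot oxidative dearomatisation/amine-catalysed desymmetrising Michael addition of a para-substituted phenol aldehyde; the formyl group on C1 is a traceless activator, removed by decarbonylation.
- Enabling feature: ring B is bought as phenol; after oxidation to the 4-methoxycyclohexa-2,5-dienone its two enone arms (C6=C7 and C9=C10, both conjugated to C8=O) are enantiotopic about the tether-bearing C5, so a chiral enamine at C1 can select C10 of one arm and leave C6=C7–C8=O as the handle for C9 and for C5=C6.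
- Ring order: ring B (phenol), then ring A (key step), then the quinone ring (from 1,2,4,5-tetramethoxybenzene, joined at C9 through C11 and oxidised last).

Key step: step 4

Remark: whichever catalyst enantiomer selects the enone arm that gives (8aR)-9 is taken, with the formyl group assumed to lie trans to the ring-B bond at C10 (anti enamine, chair transition state); the formyl-bearing centre is erased in step 5 in any case.

**Route**

Step 1
Reactants: 1 acetone; 2 pent-4-enylmagnesium bromide
Product: 3 2-methylhept-6-en-2-ol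
Conditions: THF, 0 °C to rt; aq. NH4Cl
Reagents that add atoms: none
Why: Grignard addition to the ketone should give the tertiary alcohol that serves as the tertiary carbocation source for C4.

Step 2
Reactants: 3 2-methylhept-6-en-2-ol; 4 phenol
Product: 5 4-(2-methylhept-6-en-2-yl)phenol
Conditions: 4 (4 equiv), TsOH·H2O (10 mol%), (CF3)2CHOH, 40 °C
Reagents that add atoms: none
Why: Friedel–Crafts alkylation through the tertiary carbocation should go para for steric reasons, while the monosubstituted alkene is not protonated under these mild conditions.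

Step 3
Reactants: 5 4-(2-methylhept-6-en-2-yl)phenol
Product: 7 5-(4-hydroxyphenyl)-5-methylhexanal, via vicinal diol 6 (not isolated)
Conditions: K2OsO4·2H2O (2 mol%), NaIO4 (4 equiv), 2,6-lutidine, dioxane/H2O 3:1, rt
Reagents that add atoms: sodium periodate [Na+].[O-]I(=O)(=O)=O
Why: Lemieux–Johnson cleavage of the terminal alkene (dihydroxylation, then periodate glycol cleavage) should give the aldehyde whose α-carbon is C1, and a simple alkylphenol is expected to tolerate periodate.

Step 4
Reactants: 7 5-(4-hydroxyphenyl)-5-methylhexanal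
Product: 9 (1S,4aS,8aR)-4a-methoxy-4,4-dimethyl-7-oxo-1,2,3,4,4a,7,8,8a-octahydronaphthalene-1-carbaldehyde, via methoxy dienone aldehyde 8 (not isolated)
Conditions: PhI(OAc)2 (1.05 equiv), 2-{bis[3,5-bis(trifluoromethyl)phenyl](trimethylsilyloxy)methyl}pyrrolidine (10 mol%, the enantiomer that delivers (8aR)-9), MeOH, 0 °C
Reagents that add atoms: methanol CO
Why: PhI(OAc)2 oxidises the phenol of 7 and methanol is captured at the para carbon C5 to give the achiral 4-methoxycyclohexa-2,5-dienone 8; the secondary amine then condenses with the aldehyde to an anti enamine whose α-carbon C1 adds to the β-carbon C10 of one enone arm (Michael addition), and hydrolysis of the iminium ion releases 9 and the catalyst. The closest known reaction type is the one-pot oxidative dearomatisation/amine-catalysed desymmetrising intramolecular Michael cyclisation of para-substituted phenols that carry a formylalkyl tether (organocatalytic enantioselective dearomatisation). Ring A is closed in the 6-exo-trig mode through a chair-like transition state, and the cis ring fusion is enforced because the chain on C5 can reach C10 only from its own face. C10 is set by the catalyst, whose shielded enamine face selects one of the two enantiotopic arms; C5 becomes stereogenic as a consequence of that choice (methoxy cis to H-10), and C1 follows from the E-enamine geometry. The step needs enantiotopic-arm selectivity, which the symmetry of 8 together with the chiral amine should secure, and it leaves the second arm (C6=C7–C8=O) untouched for later use; the gem-dimethyl group at C4 favours the folded conformer needed for closure.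

Step 5
Reactants: 9 (1S,4aS,8aR)-4a-methoxy-4,4-dimethyl-7-oxo-1,2,3,4,4a,7,8,8a-octahydronaphthalene-1-carbaldehyde
Product: 10 (4aR,8aS)-4a-methoxy-5,5-dimethyl-4a,5,6,7,8,8a-hexahydronaphthalen-2(1H)-one
Conditions: RhCl(PPh3)3 (1.1 equiv), xylene, 140 °C
Reagents that add atoms: none
Why: Tsuji–Wilkinson decarbonylation (oxidative addition into the formyl C–H bond, CO extrusion, reductive elimination) should remove the activating formyl group and leave C1 as CH2 without touching the enone or C10.

Step 6
Reactants: 10 (4aR,8aS)-4a-methoxy-5,5-dimethyl-4a,5,6,7,8,8a-hexahydronaphthalen-2(1H)-one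
Product: 12 (1S,4aS,8aS)-4a-methoxy-1,5,5-trimethyl-4a,5,6,7,8,8a-hexahydronaphthalen-2(1H)-one, via lithium enolate 11 (not isolated)
Conditions: LiN(iPr)2 (1.05 equiv), THF, −78 °C; MeI, −78 to −40 °C
Reagents that add atoms: iodomethane CI
Why: Kinetic α'-deprotonation can occur only at C9 because C5 is quaternary (no γ-hydrogen), and enolate methylation should place the methyl group on the convex face; this centre is planarised again in step 9, so its configuration is of no consequence.

Step 7
Reactants: 13 1,2,4,5-tetramethoxybenzene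
Product: 15 (2,3,5,6-tetramethoxyphenyl)methanol, via aryllithium 14 (not isolated)
Conditions: n-BuLi, TMEDA, THF, 0 °C to rt; (CH2O)n, rt; aq. NH4Cl
Reagents that add atoms: formaldehyde (from paraformaldehyde) C=O
Why: Directed ortho-lithiation at the position flanked by two methoxy groups followed by hydroxymethylation should give the benzylic alcohol.

Step 8
Reactants: 15 (2,3,5,6-tetramethoxyphenyl)methanol
Product: 16 3-(bromomethyl)-1,2,4,5-tetramethoxybenzene
Conditions: PBr3 (0.4 equiv), Et2O, 0 °C
Reagents that add atoms: phosphorus tribromide BrP(Br)Br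
Why: Bromination of the activated benzylic alcohol via its phosphite ester should be fast, and the bromide is used directly because it ionises easily.

Step 9
Reactants: 12 (1S,4aS,8aS)-4a-methoxy-1,5,5-trimethyl-4a,5,6,7,8,8a-hexahydronaphthalen-2(1H)-one; 16 3-(bromomethyl)-1,2,4,5-tetramethoxybenzene
Product: 18 (1S,4aS,8aS)-4a-methoxy-1,5,5-trimethyl-1-[(2,3,5,6-tetramethoxyphenyl)methyl]-4a,5,6,7,8,8a-hexahydronaphthalen-2(1H)-one, via lithium enolate 17 (not isolated)
Conditions: LiN(iPr)2 (1.1 equiv), THF/DMPU, −78 to −40 °C; 16 (1.3 equiv), −78 to −20 °C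
Reagents that add atoms: none
Why: Enolate alkylation with a reactive benzylic bromide should build quaternary C9, the electrophile entering on the convex face of the cis-fused bicycle, anti to the ring-A bonds at C5 and C10, so that C11 ends up trans to C1 and the C9 methyl cis to it.

Step 10
Reactants: 18 (1S,4aS,8aS)-4a-methoxy-1,5,5-trimethyl-1-[(2,3,5,6-tetramethoxyphenyl)methyl]-4a,5,6,7,8,8a-hexahydronaphthalen-2(1H)-one
Product: 20 (1S,8aR)-1,5,5-trimethyl-1-[(2,3,5,6-tetramethoxyphenyl)methyl]-1,5,6,7,8,8a-hexahydronaphthalen-2(3H)-one, via lithium dienolate 19 (not isolated)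
Conditions: Li (5 equiv), NH3(l)/THF, −78 °C, 15 min; isoprene; solid NH4Cl, −78 °C
Reagents that add atoms: none
Why: Dissolving-metal reduction of the enone should expel the γ-methoxide from C5 to give the extended dienolate, and kinetic protonation at the α-carbon C7 places the double bond regiospecifically at C5=C6; the electron-rich arene is not reduced in the absence of a proton donor.

Step 11
Reactants: 20 (1S,8aR)-1,5,5-trimethyl-1-[(2,3,5,6-tetramethoxyphenyl)methyl]-1,5,6,7,8,8a-hexahydronaphthalen-2(3H)-one
Product: 21 (1S,8aS)-1,5,5-trimethyl-2-methylidene-1-[(2,3,5,6-tetramethoxyphenyl)methyl]-1,2,3,5,6,7,8,8a-octahydronaphthalene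
Conditions: Cp2Ti(μ-Cl)(μ-CH2)AlMe2 (1.5 equiv), pyridine (cat.), THF/toluene, −40 to 0 °C
Reagents that add atoms: Tebbe complex Cp2Ti(μ-Cl)(μ-CH2)AlMe2 C[Al-]1(C)C[Ti](C2C=CC=C2)(C3C=CC=C3)[Cl+]1
Why: Tebbe methylenation is non-basic and should convert the hindered, easily enolised β,γ-unsaturated ketone into the exocyclic alkene without moving C5=C6 into conjugation.

Step 12
Reactants: 21 (1S,8aS)-1,5,5-trimethyl-2-methylidene-1-[(2,3,5,6-tetramethoxyphenyl)methyl]-1,2,3,5,6,7,8,8a-octahydronaphthalene
Product: 22 (1R,2S,8aS)-1,2,5,5-tetramethyl-1-[(2,3,5,6-tetramethoxyphenyl)methyl]-1,2,3,5,6,7,8,8a-octahydronaphthalene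
Conditions: H2 (4 atm), RhCl(PPh3)3 (10 mol%), toluene/EtOH, rt
Reagents that add atoms: none
Why: Homogeneous hydrogenation should reduce only the 1,1-disubstituted alkene and deliver hydrogen to C8 from the face opposite the axial C9 methyl group, giving the equatorial C8 methyl cis to the C9 methyl, while the hindered trisubstituted C5=C6 is left alone.

Step 13
Reactants: 22 (1R,2S,8aS)-1,2,5,5-tetramethyl-1-[(2,3,5,6-tetramethoxyphenyl)methyl]-1,2,3,5,6,7,8,8a-octahydronaphthalene
Product: 23 2,5-dimethoxy-3-{[(1R,2S,8aS)-1,2,5,5-tetramethyl-1,2,3,5,6,7,8,8a-octahydronaphthalen-1-yl]methyl}cyclohexa-2,5-diene-1,4-dione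
Conditions: (NH4)2Ce(NO3)6 (2.5 equiv), MeCN/H2O 2:1, 0 °C
Reagents that add atoms: water O
Why: Oxidative demethylation of a para-dimethoxy pair by tetravalent cerium should give the para-quinone; both para pairs of the symmetric arene lead to the same product.

Step 14
Reactants: 23 2,5-dimethoxy-3-{[(1R,2S,8aS)-1,2,5,5-tetramethyl-1,2,3,5,6,7,8,8a-octahydronaphthalen-1-yl]methyl}cyclohexa-2,5-diene-1,4-dione
Product: 24 2-hydroxy-5-methoxy-3-{[(1R,2S,8aS)-1,2,5,5-tetramethyl-1,2,3,5,6,7,8,8a-octahydronaphthalen-1-yl]methyl}cyclohexa-2,5-diene-1,4-dione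
Conditions: KOH (2 M aq.), MeOH, rt; then 1 M HCl
Reagents that add atoms: potassium hydroxide [K+].[OH-]
Why: Addition–elimination of hydroxide is expected at the methoxy group flanked by the carbonyl and the bulky C11 substituent, which is twisted out of conjugation and is the more electrophilic vinylogous ester, and the hydroxyquinone anion formed resists a second hydrolysis.

Step 15
Reactants: 24 2-hydroxy-5-methoxy-3-{[(1R,2S,8aS)-1,2,5,5-tetramethyl-1,2,3,5,6,7,8,8a-octahydronaphthalen-1-yl]methyl}cyclohexa-2,5-diene-1,4-dione; 25 (S)-2-methylbutan-1-amine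
Product: 26 nakijiquinone J
Conditions: 25 (3 equiv), NaHCO3, EtOH, 40 °C
Reagents that add atoms: none
Why: Addition–elimination of the primary amine at the remaining methoxy-bearing carbon (vinylogous ester to vinylogous amide) should occur only at C5 of the quinone because the hydroxyquinone half is present as its unreactive anion, and the amine stereocentre is not involved.

**Compound list**

1 | acetone | CC(C)=O | starting material
2 | pent-4-enylmagnesium bromide | C=CCCC[Mg]Br | starting material
3 | 2-methylhept-6-en-2-ol | CC(C)(O)CCCC=C | intermediate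
4 | phenol | Oc1ccccc1 | starting material
5 | 4-(2-methylhept-6-en-2-yl)phenol | CC(C)(CCCC=C)c1ccc(O)cc1 | intermediate
6 | 6-(4-hydroxyphenyl)-6-methylheptane-1,2-diol (racemic, not isolated) | CC(C)(CCCC(O)CO)c1ccc(O)cc1 | intermediate
7 | 5-(4-hydroxyphenyl)-5-methylhexanal | CC(C)(CCCC=O)c1ccc(O)cc1 | intermediate
8 | 5-(1-methoxy-4-oxocyclohexa-2,5-dien-1-yl)-5-methylhexanal (achiral, not isolated) | COC1(C=CC(=O)C=C1)C(C)(C)CCCC=O | intermediate
9 | (1S,4aS,8aR)-4a-methoxy-4,4-dimethyl-7-oxo-1,2,3,4,4a,7,8,8a-octahydronaphthalene-1-carbaldehyde | O=C1C=C[C@]2(OC)[C@H](C1)[C@@H](C=O)CCC2(C)C | intermediate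
10 | (4aR,8aS)-4a-methoxy-5,5-dimethyl-4a,5,6,7,8,8a-hexahydronaphthalen-2(1H)-one | O=C1C=C[C@]2(OC)[C@H](C1)CCCC2(C)C | intermediate
11 | lithium enolate of 10 (not isolated) | [Li+].[O-]C1=C[C@@H]2CCCC(C)(C)[C@]2(OC)C=C1 | intermediate
12 | (1S,4aS,8aS)-4a-methoxy-1,5,5-trimethyl-4a,5,6,7,8,8a-hexahydronaphthalen-2(1H)-one | O=C1C=C[C@]2(OC)[C@H]([C@@H]1C)CCCC2(C)C | intermediate
13 | 1,2,4,5-tetramethoxybenzene | COc1cc(OC)c(OC)cc1OC | starting material
14 | (2,3,5,6-tetramethoxyphenyl)lithium (not isolated) | [Li]c1c(OC)c(OC)cc(OC)c1OC | intermediate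
15 | (2,3,5,6-tetramethoxyphenyl)methanol | OCc1c(OC)c(OC)cc(OC)c1OC | intermediate
16 | 3-(bromomethyl)-1,2,4,5-tetramethoxybenzene | BrCc1c(OC)c(OC)cc(OC)c1OC | intermediate
17 | lithium enolate of 12 (not isolated) | [Li+].[O-]C1=C(C)[C@@H]2CCCC(C)(C)[C@]2(OC)C=C1 | intermediate
18 | (1S,4aS,8aS)-4a-methoxy-1,5,5-trimethyl-1-[(2,3,5,6-tetramethoxyphenyl)methyl]-4a,5,6,7,8,8a-hexahydronaphthalen-2(1H)-one | O=C1C=C[C@]2(OC)[C@H]([C@]1(C)Cc3c(OC)c(OC)cc(OC)c3OC)CCCC2(C)C | intermediate
19 | lithium dienolate from 18 (not isolated) | [Li+].[O-]C1=CC=C2[C@H]([C@]1(C)Cc3c(OC)c(OC)cc(OC)c3OC)CCCC2(C)C | intermediate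
20 | (1S,8aR)-1,5,5-trimethyl-1-[(2,3,5,6-tetramethoxyphenyl)methyl]-1,5,6,7,8,8a-hexahydronaphthalen-2(3H)-one | O=C1CC=C2[C@H]([C@]1(C)Cc3c(OC)c(OC)cc(OC)c3OC)CCCC2(C)C | intermediate
21 | (1S,8aS)-1,5,5-trimethyl-2-methylidene-1-[(2,3,5,6-tetramethoxyphenyl)methyl]-1,2,3,5,6,7,8,8a-octahydronaphthalene | C=C1CC=C2[C@H]([C@]1(C)Cc3c(OC)c(OC)cc(OC)c3OC)CCCC2(C)C | intermediate
22 | (1R,2S,8aS)-1,2,5,5-tetramethyl-1-[(2,3,5,6-tetramethoxyphenyl)methyl]-1,2,3,5,6,7,8,8a-octahydronaphthalene | C[C@H]1CC=C2[C@H]([C@]1(C)Cc3c(OC)c(OC)cc(OC)c3OC)CCCC2(C)C | intermediate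
23 | 2,5-dimethoxy-3-{[(1R,2S,8aS)-1,2,5,5-tetramethyl-1,2,3,5,6,7,8,8a-octahydronaphthalen-1-yl]methyl}cyclohexa-2,5-diene-1,4-dione | COC1=CC(=O)C(OC)=C(C[C@@]2(C)[C@@H]3CCCC(C)(C)C3=CC[C@@H]2C)C1=O | intermediate
24 | 2-hydroxy-5-methoxy-3-{[(1R,2S,8aS)-1,2,5,5-tetramethyl-1,2,3,5,6,7,8,8a-octahydronaphthalen-1-yl]methyl}cyclohexa-2,5-diene-1,4-dione | COC1=CC(=O)C(O)=C(C[C@@]2(C)[C@@H]3CCCC(C)(C)C3=CC[C@@H]2C)C1=O | intermediate
25 | (S)-2-methylbutan-1-amine | CC[C@H](C)CN | starting material
26 | nakijiquinone J, 2-hydroxy-5-{[(2S)-2-methylbutyl]amino}-3-{[(1R,2S,8aS)-1,2,5,5-tetramethyl-1,2,3,5,6,7,8,8a-octahydronaphthalen-1-yl]methyl}cyclohexa-2,5-diene-1,4-dione | CC[C@H](C)CNC1=CC(=O)C(O)=C(C[C@@]2(C)[C@@H]3CCCC(C)(C)C3=CC[C@@H]2C)C1=O | target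

**Step count and risks**

Total step count: 15. Longest linear sequence: 13 steps (steps 1–6 and 9–15); the benzylic bromide branch is steps 7–8.

Steps most likely to fail:

1. Step 4. The enamine closure may stall or lose enantiotopic-arm selectivity because the gem-dimethyl carbon C4 crowds the forming C1–C10 bond; oxidative loss of the tertiary side chain during dearomatisation is a second failure path. The fallback sets out from 7 and comes back at 9, replacing catalytic enamine control by a stoichiometric auxiliary. Phenol 7 is oxidised without amine (PhI(OAc)2, MeOH, 0 °C) and dienone aldehyde 8 is isolated. Condensation with (S)-1-amino-2-(methoxymethyl)pyrrolidine should give the hydrazone of 8 F1. Deprotonation with LiN(iPr)2 (THF, −78 °C) generates the aza-enolate, which should close ring A by intramolecular Michael addition under auxiliary control to the bicyclic hydrazone F2. Mild hydrolysis (aq. oxalic acid, Et2O) returns aldehyde 9; the enantiomeric auxiliary is used if the arm selectivity is the opposite.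

2. Step 9. C-alkylation of the fully substituted enolate may be slow, so that O-alkylation, ionisation and self-condensation of the electron-rich benzylic bromide, or erosion of facial selectivity compete. The fallback sets out from 12 and comes back at 18, exchanging the basic SN2 enolate alkylation for a cationic one. Ketone 12 is converted (LiN(iPr)2, then Me3SiCl, THF, −78 °C) into the trimethylsilyl dienol ether F3. Alkylation of F3 with 16 under SN1 conditions (ZnBr2 cat., CH2Cl2, −40 °C) should capture the stabilised tetramethoxybenzyl cation at C9 from the convex face and give 18 directly.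

3. Step 12. Metal hydride may isomerise the skipped diene into conjugation, C5=C6 may be over-reduced, or facial selectivity at C8 may be poor. The fallback sets out from 21 and comes back at 22, setting C8 under thermodynamic control and without a metal hydride. Hydroboration–oxidation (9-BBN, THF; NaOH, H2O2) is selective for the exocyclic alkene and should give the primary alcohol F4. Dess–Martin oxidation gives the aldehyde F5, which is equilibrated with DBU to the equatorial C8 epimer. Condensation with TsNHNH2 gives the tosylhydrazone F6, and reduction with catecholborane followed by NaOAc·3H2O should deliver the methyl group of 22.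

Further compounds
F1 | step 4 | (E)-hydrazone of 8 with (S)-1-amino-2-(methoxymethyl)pyrrolidine | COC[C@@H]1CCCN1/N=C/CCCC(C)(C)C2(OC)C=CC(=O)C=C2
F2 | step 4 | bicyclic hydrazone, the (S)-2-(methoxymethyl)pyrrolidin-1-yl imine of 9 | O=C1C=C[C@]2(OC)[C@H](C1)[C@@H](/C=N/N3CCC[C@H]3COC)CCC2(C)C
F3 | step 9 | trimethylsilyl dienol ether of 12 | C[Si](C)(C)OC1=C(C)[C@@H]2CCCC(C)(C)[C@]2(OC)C=C1
F4 | step 12 | C8-hydroxymethyl analogue of 22 (CH2OH in place of the C8 methyl, same configuration) | OC[C@H]1CC=C2[C@H]([C@]1(C)Cc3c(OC)c(OC)cc(OC)c3OC)CCCC2(C)C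
F5 | step 12 | C8-formyl analogue of 22 (equatorial aldehyde) | O=C[C@H]1CC=C2[C@H]([C@]1(C)Cc3c(OC)c(OC)cc(OC)c3OC)CCCC2(C)C
F6 | step 12 | tosylhydrazone of F5 | Cc1ccc(cc1)S(=O)(=O)N/N=C/[C@H]1CC=C2[C@H]([C@]1(C)Cc3c(OC)c(OC)cc(OC)c3OC)CCCC2(C)C
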